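**Retrosynthetic overview**

1. The target, (2R,3R,2'R,3'R)-β,β-carotene-2,3,2',3'-tetrol 3'-(hydrogen sulfate), comes from global desilylation, preceded by sulfation of the only free hydroxyl (O3') and selective TES removal on a C40 polyene whose two ring halves differ only in the silyl group on O3.
2. The C40 polyene comes from two successive Julia–Kocienski olefinations (C7=C8, then C7'=C8') of ring C10 tetrazolyl sulfones with the C20 dialdehyde crocetindial (C10 + C20 + C10).
3. Both sulfones come from one protected (2R,3R)-2,3-dihydroxy-β-cyclogeraniol. The strategy rests on the tetrasubstituted C5=C6 alkene of each cyclohexene ring (C1–C6), flanked by quaternary C1 and carrying C7: it is made by ring-closing metathesis of an acyclic 1,7-diene with two 1,1-disubstituted alkenes, after C2 and C3 have been set in the open chain.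
4. The diene comes from chelation-controlled addition of a 2-(silyloxymethyl)prenylstannane (from diethyl isopropylidenemalonate) through its γ-carbon to (R)-2-(PMBO)-4-methylpent-4-enal (from (S)-glycidol and isopropenylmagnesium bromide); this sets C1 and C2, and C3 comes from glycidol.
5. Ring order: the cyclohexene is formed once (step 11) on the common intermediate, before the route divides into half A (O3-TES, later sulfated) and half B (O3-TBS).

Key step: step 11

Assumption 1: the target is drawn as the free hydrogen sulfate; such a monoester would be handled as its pyridinium, tetrabutylammonium or sodium salt, and the neutral acid form is written throughout.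
Assumption 2: all-E crocetindial (compound 22) is taken as a purchasable C20 building block.
Remark: locants 1–7 and 2R,3R in the names of ring compounds follow carotenoid numbering (C1 gem-dimethyl carbon, C2 and C3 oxygenated, C5=C6 ring alkene, C7 exocyclic carbon).

**Route**

Step 1
Reactants: 1 (S)-glycidol; 2 isopropenylmagnesium bromide
Product: 3 (R)-4-methylpent-4-ene-1,2-diol
Conditions: 2 (2.5 equiv), CuI (10 mol%), THF, −30 to 0 °C; aq NH4Cl
Reagents that add atoms: none
Why: Copper-catalysed Grignard opening of the epoxide at its unsubstituted carbon (SN2) leaves the C–O stereocentre untouched, so (S)-glycidol should give the (R)-diol (the descriptor changes only through the priority rules), and this carbon becomes C3.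

Step 2
Reactants: 3 (R)-4-methylpent-4-ene-1,2-diol
Product: 4 (4R)-2-(4-methoxyphenyl)-4-(2-methylprop-2-enyl)-1,3-dioxolane (both acetal epimers)
Conditions: 4-MeOC6H4CH(OMe)2, PPTS (cat.), CH2Cl2, rt
Reagents that add atoms: 4-methoxybenzaldehyde dimethyl acetal, COC(OC)c1ccc(OC)cc1
Why: Acid-catalysed transacetalisation of the 1,2-diol should give the five-membered p-methoxybenzylidene acetal, the weak acid keeping Prins-type attack of the methallyl alkene on the oxocarbenium ion out of play.

Step 3
Reactants: 4 the p-methoxybenzylidene acetal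
Product: 5 (2R)-2-(4-methoxybenzyloxy)-4-methylpent-4-en-1-ol
Conditions: i-Bu2AlH, CH2Cl2, −78 to 0 °C; Rochelle salt
Reagents that add atoms: none
Why: Regioselective reductive acetal opening, in which i-Bu2AlH binds the less hindered primary oxygen and delivers hydride to the oxocarbenium ion, should leave the PMB group on the secondary oxygen (the later O3).

Step 4
Reactants: 5 (2R)-2-(4-methoxybenzyloxy)-4-methylpent-4-en-1-ol
Product: 6 (2R)-2-(4-methoxybenzyloxy)-4-methylpent-4-enal
Conditions: Dess–Martin periodinane, CH2Cl2, 0 °C to rt; used crude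
Reagents that add atoms: none
Why: Dess–Martin oxidation of the primary alcohol under neutral conditions should give the α-alkoxy aldehyde without epimerisation of the future C3.

Step 5
Reactants: 7 diethyl isopropylidenemalonate
Product: 8 2-(propan-2-ylidene)propane-1,3-diol
Conditions: i-Bu2AlH (4.5 equiv), CH2Cl2, −78 to 0 °C; Rochelle salt
Reagents that add atoms: none
Why: 1,2-Reduction of both conjugated esters by i-Bu2AlH in a non-coordinating solvent should give the allylic diol with the tetrasubstituted alkene intact.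

Step 6
Reactants: 8 2-(propan-2-ylidene)propane-1,3-diol
Product: 9 2-(tert-butyldimethylsilyloxymethyl)-3-methylbut-2-en-1-ol
Conditions: NaH (1.0 equiv), THF, 0 °C; TBSCl (1.0 equiv), rt
Reagents that add atoms: tert-butyldimethylsilyl chloride, CC(C)(C)[Si](C)(C)Cl
Why: Monosilylation of a symmetric diol through its monosodium alkoxide (McDougal conditions) should give mainly the mono-TBS ether, and the diol and bis-ether are recyclable.

Step 7
Reactants: 9 the mono-TBS ether
Product: 10 [2-(bromomethyl)-3-methylbut-2-enyloxy](tert-butyl)dimethylsilane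
Conditions: CBr4, PPh3, CH2Cl2, 0 °C
Reagents that add atoms: carbon tetrabromide, BrC(Br)(Br)Br
Why: Appel bromination of the primary allylic alcohol under neutral conditions should leave the TBS ether untouched.

Step 8
Reactants: 10 the allylic bromide
Product: 11 tributyl[2-(tert-butyldimethylsilyloxymethyl)-3-methylbut-2-enyl]stannane
Conditions: Bu3SnLi (from Bu3SnH, LiN(i-Pr)2), THF, −78 °C
Reagents that add atoms: tributyltin hydride, CCCC[SnH](CCCC)CCCC
Why: SN2 displacement of the primary allylic bromide by the stannyl anion should give the primary allylstannane, since the SN2' alternative would put tin on a tertiary carbon.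

Step 9
Reactants: 6 (2R)-2-(4-methoxybenzyloxy)-4-methylpent-4-enal; 11 the allylstannane
Product: 12 (4R,5R)-2-(tert-butyldimethylsilyloxymethyl)-5-(4-methoxybenzyloxy)-3,3,7-trimethylocta-1,7-dien-4-ol (carotenoid 2R,3R)
Conditions: MgBr2·OEt2 (2.5 equiv), CH2Cl2, −40 to 0 °C
Reagents that add atoms: none
Why: In this chelation-controlled Lewis acid mediated allylstannane addition (Keck-type SE2'), MgBr2 bridges the aldehyde oxygen and the PMB ether oxygen and the stannane attacks through its γ-carbon (CMe2) on the face away from the methallyl group, which should create quaternary C1 and the 2,3-syn (2R) carbinol and move the alkene to the C6 methylidene.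

Step 10
Reactants: 12 the homoallylic alcohol
Product: 13 (4R,5R)-4-(tert-butyldimethylsilyloxy)-2-(tert-butyldimethylsilyloxymethyl)-5-(4-methoxybenzyloxy)-3,3,7-trimethylocta-1,7-diene
Conditions: TBSOTf, 2,6-lutidine, CH2Cl2, 0 °C to rt
Reagents that add atoms: tert-butyldimethylsilyl triflate, CC(C)(C)[Si](C)(C)OS(=O)(=O)C(F)(F)F
Why: Silylation of the hindered neopentyl-type secondary alcohol with the silyl triflate should give the TBS ether without touching the PMB ether.

Step 11
Reactants: 13 the 1,7-diene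
Product: 14 (2R,3R)-2-O-TBS-3-O-PMB-2,3-dihydroxy-β-cyclogeraniol TBS ether, i.e. tert-butyl{[(4R,5R)-5-(tert-butyldimethylsilyloxy)-4-(4-methoxybenzyloxy)-2,6,6-trimethylcyclohex-1-en-1-yl]methoxy}dimethylsilane
Conditions: RuCl2(=CH-C6H4-2-OiPr)[1,3-bis(2-methylphenyl)imidazolidin-2-ylidene] (10 mol%, in portions), toluene (5 mM), 80 °C, Ar sparge
Reagents that add atoms: none
Why: Ring-closing olefin metathesis: the ruthenium carbene should load onto the less hindered methallyl terminus at C5, add [2+2] across the C6 methylidene to a ruthenacyclobutane and cyclorevert to the C5=C6 alkene, the carbene being regenerated with loss of ethylene. The closest known reaction type is ring-closing metathesis to tetrasubstituted cyclohexenes with N-heterocyclic carbene ruthenium catalysts bearing small N-aryl groups, including closures beside a quaternary carbon. Ring C1–C6 is closed as a six-membered carbocycle with the new alkene endocyclic and C7 already on C6 as a silyloxymethyl group. No stereocentre is formed, and C2 and C3 are not touched. The step needs ring closure to win over intermolecular metathesis and alkene migration; the gem-dimethyl group at C1 and the bulky ethers at C2 and C3 fold the chain (Thorpe–Ingold effect), homocoupling of 1,1-disubstituted alkenes is unproductive, no other alkene is present, and dilution with an argon sparge removes ethylene.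

Step 12
Reactants: 14 the protected cyclogeraniol
Product: 15 [(4R,5R)-5-(tert-butyldimethylsilyloxy)-4-(4-methoxybenzyloxy)-2,6,6-trimethylcyclohex-1-en-1-yl]methanol
Conditions: HF·pyridine, pyridine, THF, 0 °C
Reagents that add atoms: none
Why: Selective desilylation with buffered HF should cleave the primary allylic TBS ether at C7 much faster than the secondary TBS ether at O2, which is shielded by the C1 gem-dimethyl group.

Step 13
Reactants: 15 the C7 allylic alcohol
Product: 16 5-({[(4R,5R)-5-(tert-butyldimethylsilyloxy)-4-(4-methoxybenzyloxy)-2,6,6-trimethylcyclohex-1-en-1-yl]methyl}sulfanyl)-1-phenyl-1H-tetrazole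
Conditions: 1-phenyl-1H-tetrazole-5-thiol, PPh3, DIAD, THF, 0 °C to rt
Reagents that add atoms: 1-phenyl-1H-tetrazole-5-thiol, SC1=NN=NN1c1ccccc1
Why: Mitsunobu thioetherification of the primary allylic alcohol with the acidic heteroaryl thiol should give the sulfide at C7 without involving a stereocentre.

Step 14
Reactants: 16 the tetrazolyl sulfide
Product: 18 the corresponding 1-phenyl-1H-tetrazol-5-yl sulfone (O2-TBS and O3-PMB), via sulfoxide 17 (not isolated)
Conditions: (NH4)6Mo7O24·4H2O (10 mol%), 30% H2O2, EtOH, 0 °C to rt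
Reagents that add atoms: hydrogen peroxide, OO
Why: Molybdate-catalysed peroxide oxidation of the sulfide through the sulfoxide to the sulfone is selective for sulfur, so the tetrasubstituted alkene and the PMB ether should survive where a peracid would epoxidise.

Step 15
Reactants: 18 the PMB-protected sulfone
Product: 19 5-({[(4R,5R)-5-(tert-butyldimethylsilyloxy)-4-hydroxy-2,6,6-trimethylcyclohex-1-en-1-yl]methyl}sulfonyl)-1-phenyl-1H-tetrazole
Conditions: DDQ, CH2Cl2/pH 7 buffer, 0 °C
Reagents that add atoms: none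
Why: Oxidative PMB ether cleavage by DDQ, done before any polyene is present and without base, should free O3 while the O2 silyl group stays in place.

Step 16
Reactants: 19 the O3 alcohol
Product: 20 half B sulfone, 5-({[(4R,5R)-4,5-bis(tert-butyldimethylsilyloxy)-2,6,6-trimethylcyclohex-1-en-1-yl]methyl}sulfonyl)-1-phenyl-1H-tetrazole
Conditions: TBSOTf, 2,6-lutidine, CH2Cl2, 0 °C
Reagents that add atoms: tert-butyldimethylsilyl triflate, CC(C)(C)[Si](C)(C)OS(=O)(=O)C(F)(F)F
Why: Silylation of the unhindered O3 alcohol should give the half in which both ring oxygens carry TBS groups.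

Step 17
Reactants: 19 the O3 alcohol
Product: 21 half A sulfone, 5-({[(4R,5R)-5-(tert-butyldimethylsilyloxy)-2,6,6-trimethyl-4-(triethylsilyloxy)cyclohex-1-en-1-yl]methyl}sulfonyl)-1-phenyl-1H-tetrazole
Conditions: TESOTf, 2,6-lutidine, CH2Cl2, 0 °C
Reagents that add atoms: triethylsilyl triflate, CC[Si](CC)(CC)OS(=O)(=O)C(F)(F)F
Why: Silylation with the triethylsilyl triflate should mark O3 of this half with the more acid-labile TES group, the later site of the sulfate.

Step 18
Reactants: 20 half B sulfone; 22 crocetindial, (2E,4E,6E,8E,10E,12E,14E)-2,6,11,15-tetramethylhexadeca-2,4,6,8,10,12,14-heptaenedial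
Product: 24 (2R,3R)-2,3-bis(tert-butyldimethylsilyloxy)-8'-apo-β-caroten-8'-al (7E/Z mixture), via potassium sulfonyl carbanion 23 (not isolated)
Conditions: KN(SiMe3)2, THF, −78 °C; then added to 22 (3 equiv), THF, −78 °C to rt, dark
Reagents that add atoms: none
Why: In this Julia–Kocienski olefination the allylic sulfonyl carbanion should add to one aldehyde group of the excess dialdehyde and, after Smiles rearrangement and loss of sulfur dioxide and the tetrazolone, form C7=C8 as an E/Z mixture that is equilibrated in step 20.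

Step 19
Reactants: 24 the C30 aldehyde; 21 half A sulfone
Product: 26 (2R,3R,2'R,3'R)-2,3,2'-tris(tert-butyldimethylsilyloxy)-3'-(triethylsilyloxy)-β,β-carotene (7E/Z and 7'E/Z mixture), via potassium sulfonyl carbanion 25 (not isolated)
Conditions: 21 (1.3 equiv), KN(SiMe3)2, THF, −78 °C; then 24, −78 °C to rt, dark
Reagents that add atoms: none
Why: A second Julia–Kocienski olefination of the polyenal with the metalated half A sulfone should form C7'=C8' and complete the C40 skeleton, the silyl ethers being inert to the amide base.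

Step 20
Reactants: 26 the C40 isomer mixture
Product: 27 all-E (2R,3R,2'R,3'R)-2,3,2'-tris(tert-butyldimethylsilyloxy)-3'-(triethylsilyloxy)-β,β-carotene
Conditions: I2 (1 mol%), toluene, daylight, rt, Ar
Reagents that add atoms: none
Why: Iodine-catalysed E/Z equilibration of the polyene should move the strained 7Z and 7'Z isomers to the thermodynamically preferred all-E isomer, which is separated by crystallisation or chromatography.

Step 21
Reactants: 27 the all-E silyl-protected carotenoid
Product: 28 (2R,3R,2'R,3'R)-2,3,2'-tris(tert-butyldimethylsilyloxy)-β,β-caroten-3'-ol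
Conditions: PPTS (0.3 equiv), MeOH/CH2Cl2, 0 °C, dark
Reagents that add atoms: none
Why: Acid-catalysed methanolysis cleaves a TES ether far faster than TBS ethers (selective desilylation), so only O3' should be freed under conditions mild enough for a polyene that has no epoxide or allylic oxygen.

Step 22
Reactants: 28 the mono-alcohol
Product: 29 (2R,3R,2'R,3'R)-2,3,2'-tris(tert-butyldimethylsilyloxy)-β,β-caroten-3'-yl hydrogen sulfate (formed as the pyridinium salt)
Conditions: SO3·pyridine (5 equiv), pyridine, rt, dark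
Reagents that add atoms: sulfur trioxide–pyridine complex, O=S(=O)([O-])[n+]1ccccc1
Why: O-Sulfation of an alcohol with the sulfur trioxide–pyridine complex, a known route to carotenol sulfates, can only take place at O3' because every other oxygen is silylated.

Step 23
Reactants: 29 the tris-silylated sulfate
Product: 30 target, (2R,3R,2'R,3'R)-β,β-carotene-2,3,2',3'-tetrol 3'-(hydrogen sulfate) (isolated as its salt)
Conditions: Bu4NF, THF, rt to 40 °C, dark, Ar
Reagents that add atoms: none
Why: Fluoride-mediated cleavage of the three TBS ethers should leave the sulfate monoester anion and the polyene intact, the hindered O2 and O2' ethers possibly needing the gentle warming.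

**Compound list**

1 | (S)-glycidol | OC[C@H]1CO1 | starting material
2 | isopropenylmagnesium bromide | CC(=C)[Mg]Br | starting material
3 | (R)-4-methylpent-4-ene-1,2-diol | OC[C@H](O)CC(C)=C | intermediate
4 | (4R)-2-(4-methoxyphenyl)-4-(2-methylprop-2-enyl)-1,3-dioxolane | C=C(C)C[C@@H]1COC(c2ccc(OC)cc2)O1 | intermediate
5 | (2R)-2-(4-methoxybenzyloxy)-4-methylpent-4-en-1-ol | OC[C@H](OCc1ccc(OC)cc1)CC(C)=C | intermediate
6 | (2R)-2-(4-methoxybenzyloxy)-4-methylpent-4-enal | O=C[C@H](OCc1ccc(OC)cc1)CC(C)=C | intermediate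
7 | diethyl isopropylidenemalonate | CCOC(=O)C(=C(C)C)C(=O)OCC | starting material
8 | 2-(propan-2-ylidene)propane-1,3-diol | CC(C)=C(CO)CO | intermediate
9 | 2-(tert-butyldimethylsilyloxymethyl)-3-methylbut-2-en-1-ol | CC(C)=C(CO)CO[Si](C)(C)C(C)(C)C | intermediate
10 | [2-(bromomethyl)-3-methylbut-2-enyloxy](tert-butyl)dimethylsilane | CC(C)=C(CBr)CO[Si](C)(C)C(C)(C)C | intermediate
11 | tributyl[2-(tert-butyldimethylsilyloxymethyl)-3-methylbut-2-enyl]stannane | CC(C)=C(C[Sn](CCCC)(CCCC)CCCC)CO[Si](C)(C)C(C)(C)C | intermediate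
12 | (4R,5R)-2-(tert-butyldimethylsilyloxymethyl)-5-(4-methoxybenzyloxy)-3,3,7-trimethylocta-1,7-dien-4-ol | C=C(CO[Si](C)(C)C(C)(C)C)C(C)(C)[C@@H](O)[C@H](OCc1ccc(OC)cc1)CC(C)=C | intermediate
13 | (4R,5R)-4-(tert-butyldimethylsilyloxy)-2-(tert-butyldimethylsilyloxymethyl)-5-(4-methoxybenzyloxy)-3,3,7-trimethylocta-1,7-diene | C=C(CO[Si](C)(C)C(C)(C)C)C(C)(C)[C@@H](O[Si](C)(C)C(C)(C)C)[C@H](OCc1ccc(OC)cc1)CC(C)=C | intermediate
14 | protected (2R,3R)-2,3-dihydroxy-β-cyclogeraniol (O2-TBS, O3-PMB, O7-TBS) | CC1=C(CO[Si](C)(C)C(C)(C)C)C(C)(C)[C@@H](O[Si](C)(C)C(C)(C)C)[C@H](OCc2ccc(OC)cc2)C1 | intermediate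
15 | [(4R,5R)-5-(tert-butyldimethylsilyloxy)-4-(4-methoxybenzyloxy)-2,6,6-trimethylcyclohex-1-en-1-yl]methanol | CC1=C(CO)C(C)(C)[C@@H](O[Si](C)(C)C(C)(C)C)[C@H](OCc2ccc(OC)cc2)C1 | intermediate
16 | C7 1-phenyltetrazol-5-yl sulfide (O2-TBS, O3-PMB) | CC1=C(CSC2=NN=NN2c3ccccc3)C(C)(C)[C@@H](O[Si](C)(C)C(C)(C)C)[C@H](OCc4ccc(OC)cc4)C1 | intermediate
17 | C7 1-phenyltetrazol-5-yl sulfoxide (O2-TBS, O3-PMB) | CC1=C(CS(=O)C2=NN=NN2c3ccccc3)C(C)(C)[C@@H](O[Si](C)(C)C(C)(C)C)[C@H](OCc4ccc(OC)cc4)C1 | intermediate (not isolated)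
18 | C7 1-phenyltetrazol-5-yl sulfone (O2-TBS, O3-PMB) | CC1=C(CS(=O)(=O)C2=NN=NN2c3ccccc3)C(C)(C)[C@@H](O[Si](C)(C)C(C)(C)C)[C@H](OCc4ccc(OC)cc4)C1 | intermediate
19 | C7 1-phenyltetrazol-5-yl sulfone (O2-TBS, O3-H) | CC1=C(CS(=O)(=O)C2=NN=NN2c3ccccc3)C(C)(C)[C@@H](O[Si](C)(C)C(C)(C)C)[C@H](O)C1 | intermediate
20 | half B sulfone (O2-TBS, O3-TBS) | CC1=C(CS(=O)(=O)C2=NN=NN2c3ccccc3)C(C)(C)[C@@H](O[Si](C)(C)C(C)(C)C)[C@H](O[Si](C)(C)C(C)(C)C)C1 | intermediate
21 | half A sulfone (O2-TBS, O3-TES) | CC1=C(CS(=O)(=O)C2=NN=NN2c3ccccc3)C(C)(C)[C@@H](O[Si](C)(C)C(C)(C)C)[C@H](O[Si](CC)(CC)CC)C1 | intermediate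
22 | crocetindial (all-E) | O=C/C(C)=C/C=C/C(C)=C/C=C/C=C(C)/C=C/C=C(C)/C=O | starting material
23 | potassium salt of C7-metalated sulfone 20 | CC1=C([CH-]S(=O)(=O)C2=NN=NN2c3ccccc3)C(C)(C)[C@@H](O[Si](C)(C)C(C)(C)C)[C@H](O[Si](C)(C)C(C)(C)C)C1.[K+] | intermediate (not isolated)
24 | (2R,3R)-2,3-bis(tert-butyldimethylsilyloxy)-8'-apo-β-caroten-8'-al (7E/Z) | CC1=C(C=C/C(C)=C/C=C/C(C)=C/C=C/C=C(C)/C=C/C=C(C)/C=O)C(C)(C)[C@@H](O[Si](C)(C)C(C)(C)C)[C@H](O[Si](C)(C)C(C)(C)C)C1 | intermediate
25 | potassium salt of C7-metalated sulfone 21 | CC1=C([CH-]S(=O)(=O)C2=NN=NN2c3ccccc3)C(C)(C)[C@@H](O[Si](C)(C)C(C)(C)C)[C@H](O[Si](CC)(CC)CC)C1.[K+] | intermediate (not isolated)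
26 | 2,3,2'-tris-O-TBS-3'-O-TES carotenoid (7E/Z, 7'E/Z) | CC1=C(C=C/C(C)=C/C=C/C(C)=C/C=C/C=C(C)/C=C/C=C(C)/C=CC2=C(C)C[C@@H](O[Si](CC)(CC)CC)[C@H](O[Si](C)(C)C(C)(C)C)C2(C)C)C(C)(C)[C@@H](O[Si](C)(C)C(C)(C)C)[C@H](O[Si](C)(C)C(C)(C)C)C1 | intermediate
27 | all-E 2,3,2'-tris-O-TBS-3'-O-TES carotenoid | CC1=C(/C=C/C(C)=C/C=C/C(C)=C/C=C/C=C(C)/C=C/C=C(C)/C=C/C2=C(C)C[C@@H](O[Si](CC)(CC)CC)[C@H](O[Si](C)(C)C(C)(C)C)C2(C)C)C(C)(C)[C@@H](O[Si](C)(C)C(C)(C)C)[C@H](O[Si](C)(C)C(C)(C)C)C1 | intermediate
28 | all-E 2,3,2'-tris-O-TBS carotenoid 3'-ol | CC1=C(/C=C/C(C)=C/C=C/C(C)=C/C=C/C=C(C)/C=C/C=C(C)/C=C/C2=C(C)C[C@@H](O)[C@H](O[Si](C)(C)C(C)(C)C)C2(C)C)C(C)(C)[C@@H](O[Si](C)(C)C(C)(C)C)[C@H](O[Si](C)(C)C(C)(C)C)C1 | intermediate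
29 | all-E 2,3,2'-tris-O-TBS carotenoid 3'-(hydrogen sulfate) | CC1=C(/C=C/C(C)=C/C=C/C(C)=C/C=C/C=C(C)/C=C/C=C(C)/C=C/C2=C(C)C[C@@H](OS(=O)(=O)O)[C@H](O[Si](C)(C)C(C)(C)C)C2(C)C)C(C)(C)[C@@H](O[Si](C)(C)C(C)(C)C)[C@H](O[Si](C)(C)C(C)(C)C)C1 | intermediate
30 | (2R,3R,2'R,3'R)-β,β-carotene-2,3,2',3'-tetrol 3'-(hydrogen sulfate) | CC1=C(/C=C/C(C)=C/C=C/C(C)=C/C=C/C=C(C)/C=C/C=C(C)/C=C/C2=C(C)C[C@@H](OS(=O)(=O)O)[C@H](O)C2(C)C)C(C)(C)[C@@H](O)[C@H](O)C1 | target

**Step count and risks**

Total step count: 23.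
Longest linear sequence: 18 steps (steps 1–4, 9–16, 18–23, from (S)-glycidol).

Steps most likely to fail:

1. Step 11 (ring-closing metathesis). After loading at the methallyl end, the carbene may fail to engage the C6 methylidene wedged between quaternary C1 and the silyloxymethyl group. Catalyst decay, hydride-driven alkene migration or intermolecular coupling through the methallyl ends could then overtake ring closure. The fallback sets out from aldehyde 6 and comes back at alcohol 15; it closes the ring as a trisubstituted alkene and brings in C7 afterwards.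
   - MgBr2·OEt2-mediated addition of commercial tributyl(3-methylbut-2-enyl)stannane to 6, under the same chelation control, would give the reverse-prenyl alcohol F1.
   - TBSOTf/2,6-lutidine would give its silyl ether F2.
   - Second-generation Grubbs catalyst, RuCl2(=CHPh)(PCy3)(1,3-dimesitylimidazolidin-2-ylidene), would close the trisubstituted cyclohexene F3 (C5=C6–H), an undemanding closure.
   - Hydroboration–oxidation (BH3·THF; NaOH, H2O2) would give the C6 alcohol F4.
   - Dess–Martin oxidation would give the ketone F5, which can enolise only towards C5.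
   - KN(SiMe3)2/PhNTf2 would give the tetrasubstituted enol triflate F6.
   - Palladium-catalysed methoxycarbonylation (Pd(OAc)2, PPh3, CO, MeOH, Et3N, DMF) would give the methyl ester F7.
   - i-Bu2AlH reduction would give 15.

2. Step 18 (first Julia–Kocienski olefination; step 19 is of the same type). The hindered C7 carbanion may add slowly to the α-methyl polyenal and decay first, by self-condensation at the tetrazole or by proton transfer from the dialdehyde. Both aldehyde ends may also be olefinated. The fallback sets out from 14 and comes back at aldehyde 24; it replaces the sulfone by a phosphorus ylide (Wittig olefination).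
   - DDQ would cleave the PMB ether of 14 to the alcohol F8.
   - TBSOTf/2,6-lutidine would give the tris-silyl ether F9.
   - Buffered HF·pyridine would free the primary allylic alcohol F10.
   - CBr4/PPh3 would give the bromide F11.
   - PPh3 in toluene would give the phosphonium bromide F12.
   - Its ylide (NaN(SiMe3)2, THF, −78 °C to rt) would be added to excess dialdehyde 22 to give 24.

3. Step 9 (chelation-controlled allylstannane addition). Attack through the fully substituted γ-carbon may be too slow at the temperature at which the magnesium chelate holds, so that facial selectivity erodes or the α-alkoxy aldehyde epimerises.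

**Further compounds**

F1 | step 11 | (4R,5R)-5-(4-methoxybenzyloxy)-3,3,7-trimethylocta-1,7-dien-4-ol | C=CC(C)(C)[C@@H](O)[C@H](OCc1ccc(OC)cc1)CC(C)=C
F2 | step 11 | (4R,5R)-4-(tert-butyldimethylsilyloxy)-5-(4-methoxybenzyloxy)-3,3,7-trimethylocta-1,7-diene | C=CC(C)(C)[C@@H](O[Si](C)(C)C(C)(C)C)[C@H](OCc1ccc(OC)cc1)CC(C)=C
F3 | step 11 | tert-butyl{[(1R,6R)-6-(4-methoxybenzyloxy)-2,2,4-trimethylcyclohex-3-en-1-yl]oxy}dimethylsilane | CC1=CC(C)(C)[C@@H](O[Si](C)(C)C(C)(C)C)[C@H](OCc2ccc(OC)cc2)C1
F4 | step 11 | (3R,4R)-3-(tert-butyldimethylsilyloxy)-4-(4-methoxybenzyloxy)-2,2,6-trimethylcyclohexan-1-ol | CC1C(O)C(C)(C)[C@@H](O[Si](C)(C)C(C)(C)C)[C@H](OCc2ccc(OC)cc2)C1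
F5 | step 11 | (3R,4R)-3-(tert-butyldimethylsilyloxy)-4-(4-methoxybenzyloxy)-2,2,6-trimethylcyclohexan-1-one | CC1C(=O)C(C)(C)[C@@H](O[Si](C)(C)C(C)(C)C)[C@H](OCc2ccc(OC)cc2)C1
F6 | step 11 | (4R,5R)-5-(tert-butyldimethylsilyloxy)-4-(4-methoxybenzyloxy)-2,6,6-trimethylcyclohex-1-en-1-yl triflate | CC1=C(OS(=O)(=O)C(F)(F)F)C(C)(C)[C@@H](O[Si](C)(C)C(C)(C)C)[C@H](OCc2ccc(OC)cc2)C1
F7 | step 11 | methyl (4R,5R)-5-(tert-butyldimethylsilyloxy)-4-(4-methoxybenzyloxy)-2,6,6-trimethylcyclohex-1-ene-1-carboxylate | CC1=C(C(=O)OC)C(C)(C)[C@@H](O[Si](C)(C)C(C)(C)C)[C@H](OCc2ccc(OC)cc2)C1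
F8 | step 18 | (1R,6R)-6-(tert-butyldimethylsilyloxy)-4-(tert-butyldimethylsilyloxymethyl)-3,5,5-trimethylcyclohex-3-en-1-ol | CC1=C(CO[Si](C)(C)C(C)(C)C)C(C)(C)[C@@H](O[Si](C)(C)C(C)(C)C)[C@H](O)C1
F9 | step 18 | (2R,3R)-2,3-dihydroxy-β-cyclogeraniol tris-TBS ether | CC1=C(CO[Si](C)(C)C(C)(C)C)C(C)(C)[C@@H](O[Si](C)(C)C(C)(C)C)[C@H](O[Si](C)(C)C(C)(C)C)C1
F10 | step 18 | [(4R,5R)-4,5-bis(tert-butyldimethylsilyloxy)-2,6,6-trimethylcyclohex-1-en-1-yl]methanol | CC1=C(CO)C(C)(C)[C@@H](O[Si](C)(C)C(C)(C)C)[C@H](O[Si](C)(C)C(C)(C)C)C1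
F11 | step 18 | (4R,5R)-1-(bromomethyl)-4,5-bis(tert-butyldimethylsilyloxy)-2,6,6-trimethylcyclohex-1-ene | CC1=C(CBr)C(C)(C)[C@@H](O[Si](C)(C)C(C)(C)C)[C@H](O[Si](C)(C)C(C)(C)C)C1
F12 | step 18 | {[(4R,5R)-4,5-bis(tert-butyldimethylsilyloxy)-2,6,6-trimethylcyclohex-1-en-1-yl]methyl}triphenylphosphonium bromide | CC1=C(C[P+](c2ccccc2)(c2ccccc2)c2ccccc2)C(C)(C)[C@@H](O[Si](C)(C)C(C)(C)C)[C@H](O[Si](C)(C)C(C)(C)C)C1.[Br-]
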